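**Retrosynthetic overview**
1. Target 14 comes from flavone 13 by one BCl3 operation that removes both benzyl ethers and the carbonyl-chelated 5-O-methyl group.
2. Key step: ring C, the only ring formed, is closed in one operation by a Pd-catalysed three-component carbonylative alkynylation/annulation of iodophenol 5, CO gas and arylacetylene 10. C4 comes from CO, and the bonds C4a–C4, C4–C3 and O1–C2 are made together.
3. Compound 5 comes from the symmetric phenol 4 by mono-iodination (its two free positions are equivalent), and 4 comes from syringaldehyde by benzylation and Baeyer–Villiger oxidation.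
4. Compound 10 comes from 2,5-dimethoxyphenol by benzylation, para-iodination and Sonogashira coupling/desilylation.
5. Rings A and B are bought. No acetophenone, chalcone or 1,3-diketone is used.

Assumption: the SMILES has no stereocentre, stereogenic axis or stereogenic double bond, so the target is achiral and no stereocontrol is needed. Simple reagents (BnBr, NIS, mCPBA, TMS-acetylene, CO) are given with SMILES in the steps and are not numbered.

**Step 1**
Reactants: 1 syringaldehyde (4-hydroxy-3,5-dimethoxybenzaldehyde)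
Product: 2 4-(benzyloxy)-3,5-dimethoxybenzaldehyde
Conditions: BnBr (1.1 equiv), K2CO3, DMF, 60 °C
Reagents that add atoms: benzyl bromide, BrCc1ccccc1
Why: Williamson ether synthesis, in which the acidic phenoxide para to the aldehyde is the only nucleophile and its SN2 benzylation marks the future O-6 as different from the two flanking methyl ethers.

**Step 2**
Reactants: 2 4-(benzyloxy)-3,5-dimethoxybenzaldehyde
Product: 4 4-(benzyloxy)-3,5-dimethoxyphenol, via aryl formate 3 (not isolated)
Conditions: mCPBA (1.3 equiv), CH2Cl2, 0 °C to rt; concentrate; then K2CO3 (cat.), MeOH, rt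
Reagents that add atoms: mCPBA, OOC(=O)c1cccc(Cl)c1
Why: Baeyer–Villiger (Dakin-type) oxidation, in which the electron-rich aryl group migrates from the Criegee adduct to give formate 3 and mild transesterification with methanol then frees the symmetric phenol without touching any ether.

**Step 3**
Reactants: 4 4-(benzyloxy)-3,5-dimethoxyphenol
Product: 5 4-(benzyloxy)-2-iodo-3,5-dimethoxyphenol
Conditions: NIS (1.0 equiv), MeCN, −20 to 0 °C, dark
Reagents that add atoms: N-iodosuccinimide, O=C1CCC(=O)N1I
Why: Electrophilic aromatic iodination (SEAr), in which the two free ring positions are equivalent and each is ortho to OH, ortho to one OMe and para to the other, so one equivalent of NIS can give only one mono-iodide and fixes the 5,6,7-pattern.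

**Step 4**
Reactants: 6 2,5-dimethoxyphenol
Product: 7 2-(benzyloxy)-1,4-dimethoxybenzene
Conditions: BnBr (1.1 equiv), K2CO3, DMF, 60 °C
Reagents that add atoms: benzyl bromide, BrCc1ccccc1
Why: Williamson ether synthesis on the only acidic OH, giving a protecting group that falls in the same final operation as the one on ring A.

**Step 5**
Reactants: 7 2-(benzyloxy)-1,4-dimethoxybenzene
Product: 8 1-(benzyloxy)-4-iodo-2,5-dimethoxybenzene
Conditions: NIS (1.05 equiv), TFA (10 mol %), MeCN, rt
Reagents that add atoms: N-iodosuccinimide, O=C1CCC(=O)N1I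
Why: Acid-activated SEAr iodination, which goes to the only doubly activated and unhindered position (para to OBn, ortho to OMe), as 1,2,4-trialkoxybenzenes always react at C5.

**Step 6**
Reactants: 8 1-(benzyloxy)-4-iodo-2,5-dimethoxybenzene
Product: 10 1-(benzyloxy)-4-ethynyl-2,5-dimethoxybenzene, via TMS-alkyne 9 (not isolated)
Conditions: TMS-acetylene (1.3 equiv), PdCl2(PPh3)2 (2 mol %), CuI (4 mol %), Et3N/THF, 40 °C; filter, concentrate; then K2CO3 (cat.), MeOH, rt
Reagents that add atoms: ethynyltrimethylsilane, C#C[Si](C)(C)C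
Why: Sonogashira coupling of the aryl iodide, in which the silyl cap prevents double arylation and methoxide-catalysed protodesilylation of crude 9 then frees the terminal alkyne.

**Step 7 (key step)**
Reactants: 5 4-(benzyloxy)-2-iodo-3,5-dimethoxyphenol; 10 1-(benzyloxy)-4-ethynyl-2,5-dimethoxybenzene (1.2 equiv)
Product: 13 6-(benzyloxy)-2-[4-(benzyloxy)-2,5-dimethoxyphenyl]-5,7-dimethoxy-4H-chromen-4-one, via ynone 11 (not isolated), via enaminone 12 (not isolated)
Conditions: CO (20 bar), PdCl2(dppf) (5 mol %), Et2NH (solvent and base), 120 °C, autoclave, no copper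
Reagents that add atoms: carbon monoxide, [C-]#[O+]; diethylamine, CCNCC (only in intermediate 12, released again on ring closure)
Why: Carbonylative Sonogashira coupling/annulation, in which oxidative addition into C–I, CO insertion (fast for an electron-rich aryl, and favoured over direct coupling by copper-free high CO pressure) and alkynyl transfer give ynone 11, Et2NH adds in Michael fashion to give 12, and the phenol can then close only by six-membered addition–elimination, which shuts off the 5-exo aurone path.

**Step 8**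
Reactants: 13 6-(benzyloxy)-2-[4-(benzyloxy)-2,5-dimethoxyphenyl]-5,7-dimethoxy-4H-chromen-4-one
Product: 14 5,6-dihydroxy-2-(4-hydroxy-2,5-dimethoxyphenyl)-7-methoxy-4H-chromen-4-one (target)
Conditions: BCl3 (1 M in CH2Cl2, 6 equiv), pentamethylbenzene (6 equiv), CH2Cl2, −78 to 0 °C; then 1 M aq HCl/THF, rt, under argon
Reagents that add atoms: none
Why: Lewis-acid ether cleavage with a non-basic cation scavenger, in which both aryl benzyl ethers ionise at −78 °C (the benzyl cation is trapped by Friedel–Crafts alkylation of pentamethylbenzene) and on warming only the 5-OMe, held in a six-membered boron chelate with the C4 carbonyl, is demethylated by chloride, while the unchelated 7-, 2'- and 5'-OMe groups resist BCl3 at or below 0 °C.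

**Compound list**
1 | syringaldehyde (4-hydroxy-3,5-dimethoxybenzaldehyde) | COc1cc(C=O)cc(OC)c1O | starting material
2 | 4-(benzyloxy)-3,5-dimethoxybenzaldehyde | COc1cc(C=O)cc(OC)c1OCc1ccccc1 | intermediate
3 | 4-(benzyloxy)-3,5-dimethoxyphenyl formate | COc1cc(OC=O)cc(OC)c1OCc1ccccc1 | intermediate (not isolated)
4 | 4-(benzyloxy)-3,5-dimethoxyphenol | COc1cc(O)cc(OC)c1OCc1ccccc1 | intermediate
5 | 4-(benzyloxy)-2-iodo-3,5-dimethoxyphenol | Oc1cc(OC)c(OCc2ccccc2)c(OC)c1I | intermediate
6 | 2,5-dimethoxyphenol | COc1ccc(OC)c(O)c1 | starting material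
7 | 2-(benzyloxy)-1,4-dimethoxybenzene | COc1ccc(OC)c(OCc2ccccc2)c1 | intermediate
8 | 1-(benzyloxy)-4-iodo-2,5-dimethoxybenzene | COc1cc(OCc2ccccc2)c(OC)cc1I | intermediate
9 | {[4-(benzyloxy)-2,5-dimethoxyphenyl]ethynyl}trimethylsilane | COc1cc(OCc2ccccc2)c(OC)cc1C#C[Si](C)(C)C | intermediate (not isolated)
10 | 1-(benzyloxy)-4-ethynyl-2,5-dimethoxybenzene | COc1cc(OCc2ccccc2)c(OC)cc1C#C | intermediate
11 | 1-[3-(benzyloxy)-6-hydroxy-2,4-dimethoxyphenyl]-3-[4-(benzyloxy)-2,5-dimethoxyphenyl]prop-2-yn-1-one | COc1cc(OCc2ccccc2)c(OC)cc1C#CC(=O)c1c(O)cc(OC)c(OCc2ccccc2)c1OC | intermediate (not isolated)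
12 | 1-[3-(benzyloxy)-6-hydroxy-2,4-dimethoxyphenyl]-3-[4-(benzyloxy)-2,5-dimethoxyphenyl]-3-(diethylamino)prop-2-en-1-one (push–pull alkene, E/Z interconverting, geometry not defined) | CCN(CC)C(=CC(=O)c1c(O)cc(OC)c(OCc2ccccc2)c1OC)c1cc(OC)c(OCc2ccccc2)cc1OC | intermediate (not isolated)
13 | 6-(benzyloxy)-2-[4-(benzyloxy)-2,5-dimethoxyphenyl]-5,7-dimethoxy-4H-chromen-4-one | COc1cc(-c2cc(=O)c3c(OC)c(OCc4ccccc4)c(OC)cc3o2)c(OC)cc1OCc1ccccc1 | intermediate
14 | 5,6-dihydroxy-2-(4-hydroxy-2,5-dimethoxyphenyl)-7-methoxy-4H-chromen-4-one (5,6,4'-trihydroxy-7,2',5'-trimethoxyflavone, achiral) | COc1cc(-c2cc(=O)c3c(O)c(O)c(OC)cc3o2)c(OC)cc1O | target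

**Step count**
- Total steps: 8.
- Longest linear sequence: 5 steps. This is 1→2→4→5→13→14, and the branch 6→7→8→10→13→14 is equally long.

**Three steps most likely to fail, each with a fallback**

**Step 7.** The iodide is very electron-rich and flanked on both sides. The risks are slow oxidative addition, aminocarbonylation to the diethylamide, and CO-free coupling that leads to a benzofuran. The fallback drops palladium and CO and builds the ynone by polar chemistry. It sets out from 4 and 10 and comes back to the route at 11. Magnesium-mediated ortho-formylation of phenol 4 (MgCl2, Et3N, paraformaldehyde, MeCN, reflux; both ortho positions are equivalent) gives 3-(benzyloxy)-6-hydroxy-2,4-dimethoxybenzaldehyde F4. Alkyne 10 is deprotonated with n-BuLi (THF, −78 °C) to {[4-(benzyloxy)-2,5-dimethoxyphenyl]ethynyl}lithium F5. Addition of 2.2 equiv of it to F4, with NH4Cl quench, gives racemic 1-[3-(benzyloxy)-6-hydroxy-2,4-dimethoxyphenyl]-3-[4-(benzyloxy)-2,5-dimethoxyphenyl]prop-2-yn-1-ol F6. MnO2 (CH2Cl2, rt) removes the transient stereocentre and gives ynone 11. Warm Et2NH/EtOH then carries 11 through 12 to 13.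

**Step 8.** The risks are extra demethylation at 7-OMe or 5'-OMe next to the newly formed borates, C-benzylation, and air oxidation of the 5,6-catechol. The fallback separates the two kinds of cleavage and uses no boron. It sets out from 13 and comes back at 14. Hydrogenolysis (H2 1 atm, 10 % Pd/C, EtOAc/THF, rt) gives 6-hydroxy-2-(4-hydroxy-2,5-dimethoxyphenyl)-5,7-dimethoxy-4H-chromen-4-one F7. Chelation-controlled 5-O-demethylation with anhydrous AlCl3 in MeCN (60 °C), followed by warm dilute HCl to break the aluminium complex, gives 14.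

**Step 3.** Phenol 4 is a hydroquinone mono-ether, so the risks are di-iodination and oxidation to the quinone. The fallback replaces SEAr by directed ortho-metalation. It sets out from 4 and comes back at 5. MOMCl/i-Pr2NEt (CH2Cl2, 0 °C) gives 2-(benzyloxy)-1,3-dimethoxy-5-(methoxymethoxy)benzene F1. n-BuLi (1.05 equiv, THF, −78 to −20 °C) lithiates the position between OMOM and OMe once, giving [3-(benzyloxy)-2,4-dimethoxy-6-(methoxymethoxy)phenyl]lithium F2. Quenching with I2 gives 2-(benzyloxy)-4-iodo-1,3-dimethoxy-5-(methoxymethoxy)benzene F3. HCl in MeOH (40 °C) removes the acetal to give 5.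

**Further compounds**
F1 | step 3 | 2-(benzyloxy)-1,3-dimethoxy-5-(methoxymethoxy)benzene | COCOc1cc(OC)c(OCc2ccccc2)c(OC)c1
F2 | step 3 | [3-(benzyloxy)-2,4-dimethoxy-6-(methoxymethoxy)phenyl]lithium | [Li]c1c(OCOC)cc(OC)c(OCc2ccccc2)c1OC
F3 | step 3 | 2-(benzyloxy)-4-iodo-1,3-dimethoxy-5-(methoxymethoxy)benzene | COCOc1cc(OC)c(OCc2ccccc2)c(OC)c1I
F4 | step 7 | 3-(benzyloxy)-6-hydroxy-2,4-dimethoxybenzaldehyde | O=Cc1c(O)cc(OC)c(OCc2ccccc2)c1OC
F5 | step 7 | {[4-(benzyloxy)-2,5-dimethoxyphenyl]ethynyl}lithium | [Li]C#Cc1cc(OC)c(OCc2ccccc2)cc1OC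
F6 | step 7 | 1-[3-(benzyloxy)-6-hydroxy-2,4-dimethoxyphenyl]-3-[4-(benzyloxy)-2,5-dimethoxyphenyl]prop-2-yn-1-ol (racemic) | OC(C#Cc1cc(OC)c(OCc2ccccc2)cc1OC)c1c(O)cc(OC)c(OCc2ccccc2)c1OC
F7 | step 8 | 6-hydroxy-2-(4-hydroxy-2,5-dimethoxyphenyl)-5,7-dimethoxy-4H-chromen-4-one | COc1cc(-c2cc(=O)c3c(OC)c(O)c(OC)cc3o2)c(OC)cc1O
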